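The benzene ring of the chromene is built, not bought. Its six adjacent positions are C4a (carbon), C5 (OH), C6 (acyl), C7 (OMe), C8 (H) and C8a (pyran oxygen). This is the substitution pattern that a vinylketene and an alkoxyalkyne give on benzannulation. Light converts a diazoacetyl dihydropyranone into a vinylketene whose alkene is the future C8a=C4a bond. A methyl ynol ether bearing a 3-phenylisoxazol-5-yl group, the masked benzoylacetyl chain, adds to it. A pericyclic cascade then fuses the arene onto the pyranone in one operation. The C4 ketone is next turned into the C3=C4 alkene. N-O cleavage and hydrolysis, run with the phenol protected, finish the target.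

Key step: step 5

Assumption: the target is drawn as its diketo tautomer. The chelated keto-enol form expected to dominate in solution is the same compound.

Step 1
Reactants: 1 butopyronoxyl (butyl 2,2-dimethyl-4-oxo-3,4-dihydro-2H-pyran-6-carboxylate)
Product: 2 2,2-dimethyl-4-oxo-3,4-dihydro-2H-pyran-6-carboxylic acid
Conditions: LiOH (1.1 equiv), THF-H2O, 0 °C; then 1 M aq HCl to pH 1, rt
Reagents that add atoms: lithium hydroxide, [Li+].[OH-]
Why: Ester saponification of this activated alpha-alkoxyacrylate is fast at 0 °C, and any material that ring-opens under base by retro-oxa-Michael reaction should reclose on acidification, since acid is the medium in which this dihydropyranone ring forms.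

Step 2
Reactants: 2 2,2-dimethyl-4-oxo-3,4-dihydro-2H-pyran-6-carboxylic acid; 3 trimethylsilyldiazomethane
Product: 5 6-(diazoacetyl)-2,2-dimethyl-2,3-dihydro-4H-pyran-4-one, via acid chloride 4 (not isolated)
Conditions: (COCl)2, cat. DMF, CH2Cl2, 0 °C to rt, evaporate; then 3 (1.5 equiv), Et3N, THF-MeCN, 0 °C, dark
Reagents that add atoms: none
Why: Arndt-Eistert-type acylation of the diazoalkane by an acid chloride with no alpha hydrogen (so Et3N cannot form a ketene), with silicon lost on work-up; the bulky diazoalkane, the low temperature and the trisubstituted, oxygen-substituted C=C should hold back competing 1,3-dipolar cycloaddition.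

Step 3
Reactants: 6 3-phenylisoxazol-5(4H)-one
Product: 7 5-bromo-3-phenylisoxazole
Conditions: POBr3, Et3N, ClCH2CH2Cl, reflux
Reagents that add atoms: phosphorus oxybromide, O=P(Br)(Br)Br
Why: Deoxybromination, in which the 5-hydroxyisoxazole tautomer is O-phosphorylated and bromide displaces the phosphate at C5 by addition-elimination, the bromine counterpart of the standard POCl3 conversion of isoxazol-5-ones into 5-chloroisoxazoles.

Step 4
Reactants: 8 chloroacetaldehyde dimethyl acetal; 7 5-bromo-3-phenylisoxazole
Product: 11 5-(methoxyethynyl)-3-phenylisoxazole, via lithium methoxyacetylide 9 (not isolated), via bromo(methoxyethynyl)zinc 10 (not isolated)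
Conditions: Et2NH, n-BuLi (3.1 equiv each), THF, 0 °C, then 8; ZnBr2, 0 °C; evaporate Et2NH, fresh THF; 7, Pd(PPh3)4 (5 mol %), rt to 45 °C; Et3N-deactivated SiO2
Reagents that add atoms: none
Why: Loss of MeOH, loss of HCl and deprotonation give the lithium alkoxyacetylide, zinc lowers its basicity so that the bromide undergoes neither halogen-metal exchange nor substitution, and a Negishi coupling with zerovalent palladium forms the sp-sp2 bond at C5; removing the diethylamine first stops it adding to the donor-acceptor alkyne.

Step 5
Reactants: 5 6-(diazoacetyl)-2,2-dimethyl-2,3-dihydro-4H-pyran-4-one; 11 5-(methoxyethynyl)-3-phenylisoxazole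
Product: 16 5-hydroxy-7-methoxy-2,2-dimethyl-6-(3-phenylisoxazol-5-yl)chroman-4-one, via vinylketene 12 (not isolated), via vinylcyclobutenone 13 (not isolated), via dienylketene 14 (not isolated), via cyclohexadienone 15 (not isolated)
Conditions: 5 added slowly to 11 (1.3 equiv), ClCH2CH2Cl, hν (LED, 405-450 nm), 20 °C; then 80 °C
Reagents that add atoms: none
Why: Light of 405-450 nm is absorbed only by the diazo ketone (isoxazole and enone absorb at shorter wavelength), N2 is lost and C8a migrates to the carbene carbon (Wolff rearrangement, new C8-C8a bond) to give vinylketene 12, whose alkene is the ring enol ether C8a=C4a. The isoxazolyl-bearing alkyne carbon attacks the ketene carbonyl carbon and [2+2] cycloaddition (C5-C6 and C7-C8) gives 13; at 80 °C this opens reversibly by 4-pi electrocyclic cleavage of C5-C8 to 14, the isomer with ketene and pyranyl cis closes the six-membered carbocycle by disrotatory 6-pi electrocyclisation (C4a-C5), and 15 enolises to the phenol. The closest known reaction type is the Danheiser benzannulation in its photochemical Wolff variant, which joins alpha-diazo enones and alkoxyalkynes in this way. The stereocentres at C8 of 13 and C4a of 15 arise racemic and vanish on aromatisation, so none needs control. The selectivity needed is the orientation of the [2+2] step, and it is secured by the donor-acceptor polarisation MeO-C≡C-isoxazole, in which both substituents make the same carbon the nucleophile and so place the masked acyl group between OH and OMe. The ring holds the C4 ketone trans to the ketene across C8a=C4a (no oxa-6-pi escape, only H points inward at C4a), the methyl ether cannot fragment by retro-ene reaction on heating, and hydrogen bonding of the new C5-OH to C4=O slows its acylation by surplus ketene.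

Step 6
Reactants: 16 5-hydroxy-7-methoxy-2,2-dimethyl-6-(3-phenylisoxazol-5-yl)chroman-4-one
Product: 18 7-methoxy-2,2-dimethyl-6-(3-phenylisoxazol-5-yl)-2H-chromen-5-ol, via chroman-4-ol 17 (not isolated)
Conditions: NaBH4, THF-MeOH, 0 °C to rt; acetone quench, aqueous work-up; crude 17, p-TsOH·H2O (5 mol %), toluene, 50 °C, dilute
Reagents that add atoms: none
Why: Borohydride carbonyl reduction gives racemic benzylic alcohol 17 (its C4 stereocentre is erased at once) and acid-catalysed E1 dehydration at this very electron-rich position gives the conjugated C3=C4 alkene, the usual chromanone-to-chromene sequence; destroying surplus hydride before any acid is added prevents reduction of the benzylic cation or ortho-quinone methide, and NaBH4 leaves the isoxazole alone.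

Step 7
Reactants: 18 7-methoxy-2,2-dimethyl-6-(3-phenylisoxazol-5-yl)-2H-chromen-5-ol
Product: 19 5-(triisopropylsilyloxy)-7-methoxy-2,2-dimethyl-6-(3-phenylisoxazol-5-yl)-2H-chromene
Conditions: i-Pr3SiOTf, 2,6-lutidine, CH2Cl2, 0 °C to rt
Reagents that add atoms: triisopropylsilyl trifluoromethanesulfonate, CC(C)[Si](C(C)C)(C(C)C)OS(=O)(=O)C(F)(F)F
Why: O-silylation of the hindered phenol with a silyl triflate installs an acid-stable, fluoride-labile mask, so that in steps 8 and 9 the C5 oxygen cannot attack the amino-bearing carbon of the side chain and close irreversibly to a flavone-type pyranone.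

Step 8
Reactants: 19 5-(triisopropylsilyloxy)-7-methoxy-2,2-dimethyl-6-(3-phenylisoxazol-5-yl)-2H-chromene
Product: 20 (Z)-3-amino-1-[7-methoxy-2,2-dimethyl-5-(triisopropylsilyloxy)-2H-chromen-6-yl]-3-phenylprop-2-en-1-one
Conditions: Mo(CO)6 (0.6-1 equiv), MeCN-H2O, reflux; filter through Celite
Reagents that add atoms: none
Why: Reductive N-O cleavage of the isoxazole by zerovalent molybdenum with water as hydrogen source spares the chromene alkene (which catalytic hydrogenation would saturate), the aryl ethers and the silyl ether, and the enaminone is Z because of its internal N-H···O=C hydrogen bond.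

Step 9
Reactants: 20 (Z)-3-amino-1-[7-methoxy-2,2-dimethyl-5-(triisopropylsilyloxy)-2H-chromen-6-yl]-3-phenylprop-2-en-1-one
Product: 22 1-(5-hydroxy-7-methoxy-2,2-dimethyl-2H-chromen-6-yl)-3-phenylpropane-1,3-dione (target), via silyl-protected diketone 21 (not isolated)
Conditions: 1 M aq HCl, THF, rt to 40 °C, extractive work-up; then Bu4NF, AcOH, THF, 0 °C
Reagents that add atoms: water, O
Why: Acid hydrolysis of the vinylogous amide (protonation, water addition at the iminium carbon, loss of ammonium) frees the second carbonyl while the phenol is still masked, and buffered fluoride desilylation then releases the C5-OH under conditions too mild for cyclodehydration or retro-Claisen cleavage.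

Compound list
1 | butopyronoxyl (butyl 2,2-dimethyl-4-oxo-3,4-dihydro-2H-pyran-6-carboxylate) | CCCCOC(=O)C1=CC(=O)CC(C)(C)O1 | starting material
2 | 2,2-dimethyl-4-oxo-3,4-dihydro-2H-pyran-6-carboxylic acid | OC(=O)C1=CC(=O)CC(C)(C)O1 | intermediate
3 | trimethylsilyldiazomethane | C[Si](C)(C)C=[N+]=[N-] | starting material
4 | 2,2-dimethyl-4-oxo-3,4-dihydro-2H-pyran-6-carbonyl chloride | ClC(=O)C1=CC(=O)CC(C)(C)O1 | intermediate
5 | 6-(diazoacetyl)-2,2-dimethyl-2,3-dihydro-4H-pyran-4-one | [N-]=[N+]=CC(=O)C1=CC(=O)CC(C)(C)O1 | intermediate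
6 | 3-phenylisoxazol-5(4H)-one | O=C1CC(=NO1)c1ccccc1 | starting material
7 | 5-bromo-3-phenylisoxazole | Brc1cc(-c2ccccc2)no1 | intermediate
8 | chloroacetaldehyde dimethyl acetal (2-chloro-1,1-dimethoxyethane) | COC(CCl)OC | starting material
9 | lithium methoxyacetylide | [Li]C#COC | intermediate
10 | bromo(methoxyethynyl)zinc | COC#C[Zn]Br | intermediate
11 | 5-(methoxyethynyl)-3-phenylisoxazole | COC#Cc1cc(-c2ccccc2)no1 | intermediate
12 | (2,2-dimethyl-4-oxo-3,4-dihydro-2H-pyran-6-yl)ketene | O=C=CC1=CC(=O)CC(C)(C)O1 | intermediate
13 | 4-(2,2-dimethyl-4-oxo-3,4-dihydro-2H-pyran-6-yl)-3-methoxy-2-(3-phenylisoxazol-5-yl)cyclobut-2-en-1-one (racemic) | O=C1C(c2cc(-c3ccccc3)no2)=C(OC)C1C1=CC(=O)CC(C)(C)O1 | intermediate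
14 | dienylketene, ketene-bearing carbon and pyranyl group cis across the central C7=C8 bond | O=C=C(c1cc(-c2ccccc2)no1)/C(OC)=C\C1=CC(=O)CC(C)(C)O1 | intermediate
15 | 4a-H cyclohexa-2,4-dienone tautomer of 16 (racemic) | COC1=C(c2cc(-c3ccccc3)no2)C(=O)C2C(=O)CC(C)(C)OC2=C1 | intermediate
16 | 5-hydroxy-7-methoxy-2,2-dimethyl-6-(3-phenylisoxazol-5-yl)chroman-4-one | COc1cc2OC(C)(C)CC(=O)c2c(O)c1-c1cc(-c2ccccc2)no1 | intermediate
17 | 7-methoxy-2,2-dimethyl-6-(3-phenylisoxazol-5-yl)chromane-4,5-diol (racemic) | COc1cc2OC(C)(C)CC(O)c2c(O)c1-c1cc(-c2ccccc2)no1 | intermediate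
18 | 7-methoxy-2,2-dimethyl-6-(3-phenylisoxazol-5-yl)-2H-chromen-5-ol | COc1cc2OC(C)(C)C=Cc2c(O)c1-c1cc(-c2ccccc2)no1 | intermediate
19 | 5-(triisopropylsilyloxy)-7-methoxy-2,2-dimethyl-6-(3-phenylisoxazol-5-yl)-2H-chromene | COc1cc2OC(C)(C)C=Cc2c(O[Si](C(C)C)(C(C)C)C(C)C)c1-c1cc(-c2ccccc2)no1 | intermediate
20 | (Z)-3-amino-1-[7-methoxy-2,2-dimethyl-5-(triisopropylsilyloxy)-2H-chromen-6-yl]-3-phenylprop-2-en-1-one | COc1cc2OC(C)(C)C=Cc2c(O[Si](C(C)C)(C(C)C)C(C)C)c1C(=O)/C=C(\N)c1ccccc1 | intermediate
21 | 1-[7-methoxy-2,2-dimethyl-5-(triisopropylsilyloxy)-2H-chromen-6-yl]-3-phenylpropane-1,3-dione | COc1cc2OC(C)(C)C=Cc2c(O[Si](C(C)C)(C(C)C)C(C)C)c1C(=O)CC(=O)c1ccccc1 | intermediate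
22 | 1-(5-hydroxy-7-methoxy-2,2-dimethyl-2H-chromen-6-yl)-3-phenylpropane-1,3-dione (CNP0331858.0) | COc1cc2c(c(O)c1C(=O)CC(=O)c1ccccc1)C=CC(C)(C)O2 | target

Total step count: 9. Longest linear sequence: 7 (steps 1, 2, 5, 6, 7, 8, 9); steps 3 and 4 form the second branch. Acid 2 is also listed by fine-chemical suppliers, and buying it would remove step 1.

Steps most likely to fail

Step 5. Bimolecular capture of the short-lived vinylketene may be too slow, because the isoxazole damps the nucleophilicity of the ynol ether. Ketene self-reaction or acylation of the product phenol could then take over, and the thermal opening and reclosure could also stall. The fallback gives up the de novo arene and joins two finished rings.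
- It sets out from 7. Pd(PPh3)4-catalysed stannylation with hexabutylditin in hot toluene should convert 7 into 3-phenyl-5-(tributylstannyl)isoxazole F1.
- In parallel, phloroglucinol and 3-methylbut-2-enoic acid are condensed in P2O5/MeSO3H (Friedel-Crafts acylation, then oxa-Michael closure) to 5,7-dihydroxy-2,2-dimethylchroman-4-one F2.
- The unchelated 7-OH is methylated (MeI, K2CO3, acetone) to 5-hydroxy-7-methoxy-2,2-dimethylchroman-4-one F3.
- Iodination ortho to the free phenol (benzyltrimethylammonium dichloroiodate, CaCO3, CH2Cl2-MeOH) gives 5-hydroxy-6-iodo-7-methoxy-2,2-dimethylchroman-4-one F4.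
- Stille coupling of F1 and F4 (Pd(PPh3)4, CuI, CsF, DMF) comes back to the route at 16.

Step 4. The acetylide titre may be lost. Methoxide left in the pot may displace bromide at C5. The ynol ether may hydrate during isolation. The fallback replaces the one-pot organozinc process by an isolated, purified organotin reagent.
- It sets out from 8. Acetylide 9 is generated as before but trapped with Bu3SnCl.
- Tributyl(methoxyethynyl)stannane F5 is freed from amine and alkoxide by aqueous work-up and distillation.
- Stille coupling of F5 and 7 (Pd(PPh3)4, toluene, 80 °C) runs in a neutral medium without base or nucleophile and comes back at 11.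

Step 2. 1,3-Dipolar cycloaddition of the diazoalkane to the doubly activated C=C may compete with acylation, and adventitious HCl may destroy the diazo group. The fallback avoids any free diazoalkane and installs the diazo group by transfer.
- It sets out from 4. Pd(PPh3)4-catalysed acylation of MeZnCl gives 6-acetyl-2,2-dimethyl-2,3-dihydro-4H-pyran-4-one F6.
- Kinetic deprotonation with LiN(SiMe3)2 at -78 °C should occur at the unhindered acetyl CH3. The ring C3-H2 is neopentyl and belongs to the less acidic vinylogous ester.
- Trifluoroacetylation with CF3CO2CH2CF3 gives 1-(2,2-dimethyl-4-oxo-3,4-dihydro-2H-pyran-6-yl)-4,4,4-trifluorobutane-1,3-dione F7.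
- MsN3, Et3N and H2O in MeCN then effect a detrifluoroacetylative Regitz diazo transfer and come back at 5.

Further compounds
F1 | step 5 | 3-phenyl-5-(tributylstannyl)isoxazole | CCCC[Sn](CCCC)(CCCC)c1cc(-c2ccccc2)no1
F2 | step 5 | 5,7-dihydroxy-2,2-dimethylchroman-4-one | CC1(C)CC(=O)c2c(O)cc(O)cc2O1
F3 | step 5 | 5-hydroxy-7-methoxy-2,2-dimethylchroman-4-one | COc1cc(O)c2C(=O)CC(C)(C)Oc2c1
F4 | step 5 | 5-hydroxy-6-iodo-7-methoxy-2,2-dimethylchroman-4-one | COc1cc2OC(C)(C)CC(=O)c2c(O)c1I
F5 | step 4 | tributyl(methoxyethynyl)stannane | CCCC[Sn](CCCC)(CCCC)C#COC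
F6 | step 2 | 6-acetyl-2,2-dimethyl-2,3-dihydro-4H-pyran-4-one | CC(=O)C1=CC(=O)CC(C)(C)O1
F7 | step 2 | 1-(2,2-dimethyl-4-oxo-3,4-dihydro-2H-pyran-6-yl)-4,4,4-trifluorobutane-1,3-dione | O=C(CC(=O)C(F)(F)F)C1=CC(=O)CC(C)(C)O1
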